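A percent here counts units of solid substrate held, and one side product counts as two, so target and side product stand on one scale.

| setting | alder | violet | ochre |
|---|---|---|---|
| solid substrate | 0.40 M | 0.60 M | 0.40 M |
| partner | 0.72 M | 0.480 M | 0.480 M |
| temperature | 5 °C |  |  |
| remark | run made earlier | at −15 °C throughout | at 5 °C until 1.5 h, from then on at −15 °C |
| time |  | 30 h | 8.0 h |

alder run (percent of the solid substrate charged)

| time / h | target / % | side product / % |
|---|---|---|
| 1.33 | 1.3 | 2.5 |
| 2.50 | 4.9 | 6.0 |
| 4.00 | 8.2 | 16.0 |
| 5.00 | 7.7 | 25.7 |

(readings scatter by 1 percentage point)

- percent here means solid substrate units held: one side product counts as two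
- the numbers in the tables scatter by 1 percentage point (one standard deviation)
- at the start none of the solid substrate is in solution
- what has only dissolved of solid substrate counts as not reacted
- the earlier runs do not show what temperature does; that part of a forecast is a guess
- a reading or a percentage of target counts all its forms, free or not

1. which one finishes higher in share of target in all that became target or side product ("neither" within 2 percentage points) (violet / ochre / neither)
2. share of target in all that became target or side product, violet
3. share of target in all that became target or side product, ochre

The bench rule says that partner in excess stays constant (pseudo-first-order), so target over side product follows the partner charged per solid substrate charged. Ochre has 1.20 equivalents and violet 0.800, so you put ochre's ratio at 1.50 times violet's, which is more partner per substrate. My own reckoning stops there: ochre ahead, with no share attached, because the cold is a guess.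

Now test the rule on the alder run. At 4.00 h it holds 8.2% target, and that is 4.56% of its partner charge. This fraction of the partner charge gone into target, one for one, is the partner take. By that count the alder partner stands near full. Yet from 4.00 h to 5.00 h target reads 8.2% and then 7.7%, flat within the scatter, while side product climbs from 16.0% to 25.7%. That is where the rule stops: a constant partner doesn't give a stalled target, so either target is leaving or partner is going elsewhere, and the alder run has no partner reading to tell which.

The forecast puts ochre ahead, with 33% for ochre and 24% for violet, saying “Violet has more substrate, less partner and a long run, so more target is eaten”.

The flask gives ochre, with 28.8% for ochre and 23.0% for violet, so the order is the forecast's and both shares lie within tolerance of its numbers.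

    solid substrate ⇌ dissolved substrate, rate k1*(cs1 - [dissolved substrate]) while solid is left; crystals form when [dissolved substrate] > cs1 (solubility = 0.210 M, k = 0.380 /h)
    dissolved substrate + partner → target (k = 0.380 /M/h, Ea = 60.0 kJ/mol)
    2 dissolved substrate → side product (k = 1.30 /M/h, Ea = 72.0 kJ/mol)
    solid product ⇌ target, rate k4*(cs4 - [target]) while solid is left; crystals form when [target] > cs4 (solubility = 0.190 M, k = 4.80 /h)
    solid substrate → decomposition product (k = 2.80 × 10⁻⁴ /h, Ea = 113 kJ/mol)
    2 partner → homo dimer (k = 0.670 /M/h, Ea = 71.0 kJ/mol)
    (constants at 5 °C)

In ochre at 8.00 h the partner take is 3.79%, beside the 4.56% read in the alder run, yet 60.1% of the partner charge is gone, and in ochre the path from two partner to homo dimer uses partner 5.6 times as fast as the target path at 2.09 h and 2.6 times as fast at 8.00 h. Violet at 30.0 h shows a partner take of 13.1% against 70.0% of its partner gone, with 30% of the charge left.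

The runs were computed for an exercise; noise was put on by code.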